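The readings were computed with constants of no real substance.

Amounts first: the west flask held 0.150 M Sub and 0.180 M Rgt, the north-west charge divided by 4.00 in both species, so I treated it as the north-west run on a slower clock.

| flask | Sub | Rgt | time |
|---|---|---|---|
| north-west | 0.600 M | 0.720 M |  |
| north-east | 0.240 M | 0.360 M |  |
| east | 1.80 M | 0.720 M |  |
| south-east | 0.600 M | 1.10 M |  |
| west | 0.150 M | 0.180 M | 45 h |

- north-west run (time / h: [Prd] / M): 9.0: 0.150; 18: 0.271; 27: 0.314; 36: 0.325; 45: 0.333
- north-east run (time / h: [Prd] / M): 9.0: 0.013; 18: 0.039; 27: 0.058; 36: 0.088; 45: 0.100
- east run (time / h: [Prd] / M): 9.0: 0.416; 18: 0.473; 27: 0.501; 36: 0.518; 45: 0.529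
- south-east run (time / h: [Prd] / M): 9.0: 0.246; 18: 0.363; 27: 0.413; 36: 0.430; 45: 0.436

(readings scatter by 0.003 M)

- Overall: Sub + Rgt -> Prd.
- Constant volume, constant temperature.
- "The second partner" is Rgt.
- An order is taken over about fifteen percent of the charge, up and down.

1. order of the initial rate in [Sub], near the charge of the north-west run, the rate being that where two percent of its Sub are Prd (one fixed amount of Prd, the same in the runs compared)
2. order of the initial rate in [Rgt], near the charge of the north-west run, the rate being that where two percent of its Sub are Prd
3. Prd in the west run at 45 h, as a share of the Sub charged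

I measured that slowing by the fractional-life method. The north-west run had 25.0% of its Sub as Prd at 9.0 h, and the north-east run had 24.2% at 27 h. I took these as one share, so the time stretched by 3.00, while the mean charge, the square root of c(Sub) times c(Rgt), fell by a factor of 2.24. That gave 1.37, my clock exponent: the power to which a dilution factor is raised to give the stretch in time to one share of Sub.

For the west run, the exponent turned the dilution into a stretch of 6.64, so its 45 h counted as 6.78 h of the north-west run. A straight line from zero to the first north-west reading then gave 18.8% of the Sub as Prd, which is 0.0282 M. I told my successor to expect that amount and to add neither species, because my reckoning rested on the Sub-to-Rgt ratio of 0.833 shared with the north-west run.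

The forecast gave orders of 1.2 in Sub and 1.2 in Rgt and a west value of 13%, lower than my figure, and held that the plateaus “fit a reversible reaction”.

The flask gave orders of 1.1 in Sub and 0.76 in Rgt, and the west run reached 22.4%, higher than my figure by 3.6 percentage points.

    Sub + Rgt ⇌ Int (0.1008 L mol⁻¹ h⁻¹, 0.03744 h⁻¹)
    Int → Prd (0.04248 h⁻¹)
    2 Rgt → G (0.1649 L mol⁻¹ h⁻¹)
    Sub + Rgt + Prd → 2 Prd (3.222 L² mol⁻² h⁻¹)

In the south-east run, extra Rgt raised the mean charge by a factor of 1.24. With my clock exponent of 1.37, Prd in the south-east run was due at a quarter of the charge at 6.64 h, against 8.87 h in the north-west run, and it stood there at 6.20 h. Rgt pairing with itself to G held the west run at 22.4%; with that step taken away, the west run reached 48.5%.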